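**Retrosynthetic overview**
1. Ring B is closed last: the C9–C10 bond is made by an intramolecular Hosomi–Sakurai conjugate allylation of a ring A enone, which sets C9, C10, the cis ring fusion and the exocyclic C8=C17 alkene; the C2 carbinol then comes from the ketone.
2. Ring A is made first by an Ireland–Claisen ring contraction of a six-membered lactone (C4–C5 bond), transferring the C1–O chirality to quaternary C4 and to C5.
3. The lactone comes from ring-closing metathesis of the methacrylate of a Brown syn-alkoxyallylation adduct of an (E)-enal; this is the only reagent-controlled stereo step.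
4. The enal/allylsilane chain comes from methyl geranate: ozonolysis, 2-(silylmethyl)vinyl Grignard addition, vinyl-ether Claisen (fixes the allylsilane geometry), Wittig.

Assumptions: positions are given in labdane numbering (C1–C20), with the C10 methyl defining the β-face; methyl (E)-geranate 1 and allyl methoxymethyl ether 12 are taken as purchasable; the borane from (+)-α-pinene is taken to attack the Si face of the enal, and if the opposite sense were found the antipodal borane would be used.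

**Step 1**
Reactants: 1 methyl (2E)-3,7-dimethylocta-2,6-dienoate (methyl geranate)
Product: 3 methyl (2E)-3-methyl-6-oxohex-2-enoate, via ozonide 2 (not isolated)
Conditions: O3 (1.0 equiv), CH2Cl2, −78 °C; then Me2S, −78 °C to rt
Reagents that add atoms: ozone, [O-][O+]=O
Why: Chemoselective ozonolysis with reductive work-up, because ozone attacks the electron-rich 6,7-alkene far faster than the ester-conjugated 2,3-alkene, so the (E)-enoate that becomes C13=C14 survives unchanged.

**Step 2**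
Reactants: 3 methyl (2E)-3-methyl-6-oxohex-2-enoate; 4 (2-bromoallyl)trimethylsilane
Product: 6 methyl (2E)-6-hydroxy-3-methyl-7-[(trimethylsilyl)methyl]octa-2,7-dienoate (racemic), via alkenylmagnesium bromide 5 (not isolated)
Conditions: 4, Mg, THF, rt; then 3, THF, −78 °C; aq NH4Cl
Reagents that add atoms: none
Why: Grignard 1,2-addition to the aldehyde is much faster at −78 °C than attack on the β,β-disubstituted enoate, and the racemic carbinol centre is erased in step 3.

**Step 3**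
Reactants: 6 methyl (2E)-6-hydroxy-3-methyl-7-[(trimethylsilyl)methyl]octa-2,7-dienoate; 7 vinyl acetate
Product: 9 methyl (2E,6Z)-3-methyl-10-oxo-7-[(trimethylsilyl)methyl]deca-2,6-dienoate, via allyl vinyl ether 8 (not isolated)
Conditions: [Ir(cod)Cl]2 (1 mol %), Na2CO3 (0.6 equiv), PhMe, 100 °C; then 140 °C (sealed tube)
Reagents that add atoms: none
Why: Iridium-catalysed transfer vinylation followed by a Claisen rearrangement through a chair transition state with the CH2CH2 chain pseudo-equatorial places C7 trans to C11, so the CH2SiMe3 group is cis to C11 (6Z), the geometry required in step 11.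

**Step 4**
Reactants: 9 methyl (2E,6Z)-3-methyl-10-oxo-7-[(trimethylsilyl)methyl]deca-2,6-dienoate; 10 2-(triphenylphosphoranylidene)propanal
Product: 11 methyl (2E,6Z,10E)-3,11-dimethyl-12-oxo-7-[(trimethylsilyl)methyl]dodeca-2,6,10-trienoate
Conditions: PhMe, 90 °C
Reagents that add atoms: none
Why: Wittig olefination with the stabilised α-methyl ylide is E-selective and installs C1, C10 and C20 as the (E)-2-methyl enal.

**Step 5**
Reactants: 11 methyl (2E,6Z,10E)-3,11-dimethyl-12-oxo-7-[(trimethylsilyl)methyl]dodeca-2,6,10-trienoate; 12 3-(methoxymethoxy)prop-1-ene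
Product: 17 methyl (2E,6Z,10E,12R,13R)-12-hydroxy-13-(methoxymethoxy)-3,11-dimethyl-7-[(trimethylsilyl)methyl]pentadeca-2,6,10,14-tetraenoate, via lithiated allyl ether 13 (not isolated), via lithium borate 14 (not isolated), via allylborane 15 (not isolated), via borinic ester 16 (not isolated)
Conditions: 12, s-BuLi, THF, −78 °C; (−)-Ipc2BOMe; BF3·OEt2; then 11, −78 °C; NaOH, H2O2, 0 °C to rt
Reagents that add atoms: none
Why: Brown asymmetric (Z)-γ-alkoxyallylboration through a closed chair transition state gives the syn 1,2-diol monoether, and the isopinocampheyl groups from (+)-α-pinene direct attack to the Si face of the enal, setting C1 (12R, the centre that later controls C4 and C5) and C2 (13R).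

**Step 6**
Reactants: 17 methyl (2E,6Z,10E,12R,13R)-12-hydroxy-13-(methoxymethoxy)-3,11-dimethyl-7-[(trimethylsilyl)methyl]pentadeca-2,6,10,14-tetraenoate; 18 methacryloyl chloride
Product: 19 methyl (2E,6Z,10E,12R,13R)-13-(methoxymethoxy)-3,11-dimethyl-12-[(2-methylprop-2-enoyl)oxy]-7-[(trimethylsilyl)methyl]pentadeca-2,6,10,14-tetraenoate
Conditions: Et3N, DMAP (10 mol %), CH2Cl2, 0 °C to rt
Reagents that add atoms: none
Why: DMAP-catalysed acylation of the secondary allylic alcohol brings in C4, its methyl and the future carboxyl carbon without touching a stereocentre.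

**Step 7**
Reactants: 19 methyl (2E,6Z,10E,12R,13R)-13-(methoxymethoxy)-3,11-dimethyl-12-[(2-methylprop-2-enoyl)oxy]-7-[(trimethylsilyl)methyl]pentadeca-2,6,10,14-tetraenoate
Product: 20 methyl (2E,6Z,10E)-11-[(2R,3R)-3-(methoxymethoxy)-5-methyl-6-oxo-3,6-dihydro-2H-pyran-2-yl]-3-methyl-7-[(trimethylsilyl)methyl]dodeca-2,6,10-trienoate
Conditions: (H2IMes)(PCy3)Cl2Ru=CHPh (second-generation Grubbs catalyst, 5 mol %), CH2Cl2 (5 mM), 40 °C
Reagents that add atoms: none
Why: Ring-closing metathesis between the terminal vinyl group and the methacrylate closes the unsaturated six-membered lactone (C3=C4), while the trisubstituted alkenes are inert to the ruthenium carbene.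

**Step 8**
Reactants: 20 methyl (2E,6Z,10E)-11-[(2R,3R)-3-(methoxymethoxy)-5-methyl-6-oxo-3,6-dihydro-2H-pyran-2-yl]-3-methyl-7-[(trimethylsilyl)methyl]dodeca-2,6,10-trienoate
Product: 24 (1R,2S,5R)-5-(methoxymethoxy)-2-[(3Z,7E)-9-methoxy-7-methyl-9-oxo-3-[(trimethylsilyl)methyl]nona-3,7-dien-1-yl]-1,3-dimethylcyclohex-3-ene-1-carboxylic acid, via lithium enolate 21 (not isolated), via ketene silyl acetal 22 (not isolated), via trimethylsilyl ester 23 (not isolated)
Conditions: LiBH(s-Bu)3 (1.05 equiv), THF, −78 °C; Me3SiCl, Et3N, −78 °C to rt; PhMe, 100 °C; aq citric acid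
Reagents that add atoms: none
Why: Conjugate reduction gives the lactone enolate, and after O-silylation an Ireland–Claisen ring contraction through the ring-enforced boat transition state exchanges the C1–O bond suprafacially for the C4–C5 bond, so the (1R) carbinol and the (E)-C5=C10 alkene fix quaternary C4 and C5 with the carboxyl cis to the side chain.

**Step 9**
Reactants: 24 (1R,2S,5R)-5-(methoxymethoxy)-2-[(3Z,7E)-9-methoxy-7-methyl-9-oxo-3-[(trimethylsilyl)methyl]nona-3,7-dien-1-yl]-1,3-dimethylcyclohex-3-ene-1-carboxylic acid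
Product: 25 (1R,2S,5R)-5-hydroxy-2-[(3Z,7E)-9-methoxy-7-methyl-9-oxo-3-[(trimethylsilyl)methyl]nona-3,7-dien-1-yl]-1,3-dimethylcyclohex-3-ene-1-carboxylic acid
Conditions: ZnBr2 (1 equiv), n-PrSH (3 equiv), CH2Cl2, 0 °C
Reagents that add atoms: none
Why: Lewis acid/thiol cleavage of the methoxymethyl acetal (the thiol traps the oxocarbenium ion) frees the allylic alcohol under conditions mild enough for the allylsilane, with no stereocentre touched.

**Step 10**
Reactants: 25 (1R,2S,5R)-5-hydroxy-2-[(3Z,7E)-9-methoxy-7-methyl-9-oxo-3-[(trimethylsilyl)methyl]nona-3,7-dien-1-yl]-1,3-dimethylcyclohex-3-ene-1-carboxylic acid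
Product: 26 (1R,2S)-2-[(3Z,7E)-9-methoxy-7-methyl-9-oxo-3-[(trimethylsilyl)methyl]nona-3,7-dien-1-yl]-1,3-dimethyl-5-oxocyclohex-3-ene-1-carboxylic acid
Conditions: MnO2 (20 equiv), CH2Cl2, rt
Reagents that add atoms: none
Why: MnO2 oxidises only the allylic alcohol, giving the β-methyl enone that ring B closure needs (the C2 centre is given up here and reset in step 12).

**Step 11**
Reactants: 26 (1R,2S)-2-[(3Z,7E)-9-methoxy-7-methyl-9-oxo-3-[(trimethylsilyl)methyl]nona-3,7-dien-1-yl]-1,3-dimethyl-5-oxocyclohex-3-ene-1-carboxylic acid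
Product: 27 (1R,4aR,5S,8aS)-5-[(3E)-5-methoxy-3-methyl-5-oxopent-3-en-1-yl]-1,4a-dimethyl-6-methylidene-3-oxodecahydronaphthalene-1-carboxylic acid
Conditions: EtAlCl2 (3 equiv), CH2Cl2, −78 to 0 °C; aq Rochelle salt, then dilute HCl
Reagents that add atoms: none
Why: Intramolecular Hosomi–Sakurai conjugate allylation (SE2′): the chain on the α-face of C5 can reach only the α-face of C10 so the decalin is cis-fused, the chair-like closure puts C11 equatorial (from the 6Z allylsilane) which sets C9, and loss of silicon leaves the exocyclic C8=C17 alkene.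

**Step 12**
Reactants: 27 (1R,4aR,5S,8aS)-5-[(3E)-5-methoxy-3-methyl-5-oxopent-3-en-1-yl]-1,4a-dimethyl-6-methylidene-3-oxodecahydronaphthalene-1-carboxylic acid
Product: 29 (1R,3S,4aR,5S,8aS)-3-hydroxy-5-[(3E)-5-methoxy-3-methyl-5-oxopent-3-en-1-yl]-1,4a-dimethyl-6-methylidenedecahydronaphthalene-1-carboxylic acid, via acyloxyborohydride 28 (not isolated)
Conditions: Me4NBH(OAc)3 (3 equiv), AcOH (5 equiv), MeCN, −20 °C to rt
Reagents that add atoms: none
Why: Proposed new method: the axial C4 carboxyl exchanges onto boron to give an acyloxyborohydride that can deliver hydride only intramolecularly to the α-face of the 1,3-diaxially placed C2 ketone, giving the equatorial 2β-alcohol, while the reagent is too weak to reduce the ketone intermolecularly; the closest known reaction is the hydroxyl-directed Saksena–Evans reduction of β-hydroxy ketones with Me4NBH(OAc)3.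

**Step 13**
Reactants: 29 (1R,3S,4aR,5S,8aS)-3-hydroxy-5-[(3E)-5-methoxy-3-methyl-5-oxopent-3-en-1-yl]-1,4a-dimethyl-6-methylidenedecahydronaphthalene-1-carboxylic acid
Product: 30 (1R,3S,4aR,5S,8aS)-5-[(3E)-4-carboxy-3-methylbut-3-en-1-yl]-3-hydroxy-1,4a-dimethyl-6-methylidenedecahydronaphthalene-1-carboxylic acid (target)
Conditions: LiOH (5 equiv), THF/MeOH/H2O, 45 °C; then 1 M HCl
Reagents that add atoms: lithium hydroxide, [Li+].[OH-]
Why: Saponification of the only remaining ester (the hindered C4 carboxyl was never esterified) gives the diacid without touching a stereocentre or the alkene geometry.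

**Compound list** (Ipc = isopinocampheyl from (+)-α-pinene)

1 | methyl (2E)-3,7-dimethylocta-2,6-dienoate (methyl geranate) | CC(C)=CCC/C(C)=C/C(=O)OC | starting material
2 | methyl (2E)-5-(5,5-dimethyl-1,2,4-trioxolan-3-yl)-3-methylpent-2-enoate (ozonide, racemic) | CC1(C)OOC(CC/C(C)=C/C(=O)OC)O1 | intermediate
3 | methyl (2E)-3-methyl-6-oxohex-2-enoate | O=CCC/C(C)=C/C(=O)OC | intermediate
4 | (2-bromoallyl)trimethylsilane | C=C(Br)C[Si](C)(C)C | starting material
5 | bromo[3-(trimethylsilyl)prop-1-en-2-yl]magnesium | C=C([Mg]Br)C[Si](C)(C)C | intermediate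
6 | methyl (2E)-6-hydroxy-3-methyl-7-[(trimethylsilyl)methyl]octa-2,7-dienoate (racemic at C6) | C=C(C[Si](C)(C)C)C(O)CC/C(C)=C/C(=O)OC | intermediate
7 | vinyl acetate | C=COC(C)=O | starting material
8 | methyl (2E)-6-(ethenyloxy)-3-methyl-7-[(trimethylsilyl)methyl]octa-2,7-dienoate (racemic) | C=COC(CC/C(C)=C/C(=O)OC)C(=C)C[Si](C)(C)C | intermediate
9 | methyl (2E,6Z)-3-methyl-10-oxo-7-[(trimethylsilyl)methyl]deca-2,6-dienoate | O=CCC/C(C[Si](C)(C)C)=C/CC/C(C)=C/C(=O)OC | intermediate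
10 | 2-(triphenylphosphoranylidene)propanal | CC(C=O)=P(c1ccccc1)(c1ccccc1)c1ccccc1 | starting material
11 | methyl (2E,6Z,10E)-3,11-dimethyl-12-oxo-7-[(trimethylsilyl)methyl]dodeca-2,6,10-trienoate | O=C/C(C)=C/CC/C(C[Si](C)(C)C)=C/CC/C(C)=C/C(=O)OC | intermediate
12 | 3-(methoxymethoxy)prop-1-ene (allyl methoxymethyl ether) | C=CCOCOC | starting material
13 | [(2Z)-3-(methoxymethoxy)prop-2-en-1-yl]lithium | [Li]C/C=C\OCOC | intermediate
14 | lithium methoxy[(2Z)-3-(methoxymethoxy)prop-2-en-1-yl]bis(isopinocampheyl)borate | [Li+].CO[B-](C/C=C\OCOC)([C@@H]1C[C@@H]2C[C@H]([C@H]1C)C2(C)C)[C@@H]1C[C@@H]2C[C@H]([C@H]1C)C2(C)C | intermediate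
15 | [(2Z)-3-(methoxymethoxy)prop-2-en-1-yl]bis(isopinocampheyl)borane | COCO/C=C\CB([C@@H]1C[C@@H]2C[C@H]([C@H]1C)C2(C)C)[C@@H]1C[C@@H]2C[C@H]([C@H]1C)C2(C)C | intermediate
16 | bis(isopinocampheyl)borinic ester of alcohol 17 (O-boryl at C12) | B([C@@H]1C[C@@H]2C[C@H]([C@H]1C)C2(C)C)([C@@H]1C[C@@H]2C[C@H]([C@H]1C)C2(C)C)O[C@H](/C(C)=C/CC/C(C[Si](C)(C)C)=C/CC/C(C)=C/C(=O)OC)[C@H](OCOC)C=C | intermediate
17 | methyl (2E,6Z,10E,12R,13R)-12-hydroxy-13-(methoxymethoxy)-3,11-dimethyl-7-[(trimethylsilyl)methyl]pentadeca-2,6,10,14-tetraenoate (syn) | O[C@H](/C(C)=C/CC/C(C[Si](C)(C)C)=C/CC/C(C)=C/C(=O)OC)[C@H](OCOC)C=C | intermediate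
18 | methacryloyl chloride | C=C(C)C(Cl)=O | starting material
19 | methyl (2E,6Z,10E,12R,13R)-13-(methoxymethoxy)-3,11-dimethyl-12-[(2-methylprop-2-enoyl)oxy]-7-[(trimethylsilyl)methyl]pentadeca-2,6,10,14-tetraenoate | C=C(C)C(=O)O[C@H](/C(C)=C/CC/C(C[Si](C)(C)C)=C/CC/C(C)=C/C(=O)OC)[C@H](OCOC)C=C | intermediate
20 | methyl (2E,6Z,10E)-11-[(2R,3R)-3-(methoxymethoxy)-5-methyl-6-oxo-3,6-dihydro-2H-pyran-2-yl]-3-methyl-7-[(trimethylsilyl)methyl]dodeca-2,6,10-trienoate | CC1=C[C@@H](OCOC)[C@@H](/C(C)=C/CC/C(C[Si](C)(C)C)=C/CC/C(C)=C/C(=O)OC)OC1=O | intermediate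
21 | lithium enolate of the saturated lactone (lithium (2R,3R)-3-(methoxymethoxy)-5-methyl-2-alkenyl-3,4-dihydro-2H-pyran-6-olate) | [Li]OC1=C(C)C[C@@H](OCOC)[C@@H](/C(C)=C/CC/C(C[Si](C)(C)C)=C/CC/C(C)=C/C(=O)OC)O1 | intermediate
22 | trimethylsilyl ketene acetal of the saturated lactone ((2R,3R)-3-(methoxymethoxy)-5-methyl-6-(trimethylsilyloxy)-3,4-dihydro-2H-pyran bearing the C2 alkenyl chain) | C[Si](C)(C)OC1=C(C)C[C@@H](OCOC)[C@@H](/C(C)=C/CC/C(C[Si](C)(C)C)=C/CC/C(C)=C/C(=O)OC)O1 | intermediate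
23 | trimethylsilyl ester of acid 24 | COC(=O)/C=C(C)/CC/C=C(C[Si](C)(C)C)/CC[C@H]1C(C)=C[C@H](OCOC)C[C@@]1(C)C(=O)O[Si](C)(C)C | intermediate
24 | (1R,2S,5R)-5-(methoxymethoxy)-2-[(3Z,7E)-9-methoxy-7-methyl-9-oxo-3-[(trimethylsilyl)methyl]nona-3,7-dien-1-yl]-1,3-dimethylcyclohex-3-ene-1-carboxylic acid (carboxyl cis to the side chain, trans to the ether) | COC(=O)/C=C(C)/CC/C=C(C[Si](C)(C)C)/CC[C@H]1C(C)=C[C@H](OCOC)C[C@@]1(C)C(=O)O | intermediate
25 | (1R,2S,5R)-5-hydroxy-2-[(3Z,7E)-9-methoxy-7-methyl-9-oxo-3-[(trimethylsilyl)methyl]nona-3,7-dien-1-yl]-1,3-dimethylcyclohex-3-ene-1-carboxylic acid | COC(=O)/C=C(C)/CC/C=C(C[Si](C)(C)C)/CC[C@H]1C(C)=C[C@H](O)C[C@@]1(C)C(=O)O | intermediate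
26 | (1R,2S)-2-[(3Z,7E)-9-methoxy-7-methyl-9-oxo-3-[(trimethylsilyl)methyl]nona-3,7-dien-1-yl]-1,3-dimethyl-5-oxocyclohex-3-ene-1-carboxylic acid | COC(=O)/C=C(C)/CC/C=C(C[Si](C)(C)C)/CC[C@H]1C(C)=CC(=O)C[C@@]1(C)C(=O)O | intermediate
27 | (1R,4aR,5S,8aS)-5-[(3E)-5-methoxy-3-methyl-5-oxopent-3-en-1-yl]-1,4a-dimethyl-6-methylidene-3-oxodecahydronaphthalene-1-carboxylic acid (cis-fused) | C=C1CC[C@H]2[C@](C)(CC(=O)C[C@@]2(C)C(=O)O)[C@H]1CC/C(C)=C/C(=O)OC | intermediate
28 | tetramethylammonium diacetoxy(hydrido)borate bound through the C1 carboxylate of 27 | C=C1CC[C@H]2[C@](C)(CC(=O)C[C@@]2(C)C(=O)O[BH-](OC(C)=O)OC(C)=O)[C@H]1CC/C(C)=C/C(=O)OC.C[N+](C)(C)C | intermediate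
29 | (1R,3S,4aR,5S,8aS)-3-hydroxy-5-[(3E)-5-methoxy-3-methyl-5-oxopent-3-en-1-yl]-1,4a-dimethyl-6-methylidenedecahydronaphthalene-1-carboxylic acid | C=C1CC[C@H]2[C@](C)(C[C@H](O)C[C@@]2(C)C(=O)O)[C@H]1CC/C(C)=C/C(=O)OC | intermediate
30 | (1R,3S,4aR,5S,8aS)-5-[(3E)-4-carboxy-3-methylbut-3-en-1-yl]-3-hydroxy-1,4a-dimethyl-6-methylidenedecahydronaphthalene-1-carboxylic acid (2β-hydroxy-5β-labda-8(17),13E-diene-15,18-dioic acid) | C=C1CC[C@H]2[C@](C)(C[C@H](O)C[C@@]2(C)C(=O)O)[C@H]1CC/C(C)=C/C(=O)O | target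

**Totals**
Total step count: 13. Longest linear sequence: 13 steps (from 1; all other components are purchased).

**Three steps most likely to fail, with fallbacks**

Step 11 (ring B closure). The conjugate allylation must join a trisubstituted allylsilane carbon to a β,β-disubstituted enone carbon next to a quaternary centre, and protodesilylation or the C9 epimer may compete. The fallback sets out from 26 and comes back at 27, replacing the polar closure by a radical one. Bromodesilylation of the allylsilane with NBS (CH2Cl2, −78 °C) gives the transposed allylic bromide (1R,2S)-2-[(7E)-4-bromo-9-methoxy-7-methyl-3-methylidene-9-oxonon-7-en-1-yl]-1,3-dimethyl-5-oxocyclohex-3-ene-1-carboxylic acid F2. Bu3SnH/AIBN (slow addition, PhH, 80 °C) then gives the allyl radical, which closes 6-exo-trig through C9 onto the enone carbon C10, and hydrogen transfer to the α-keto radical gives 27.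

Step 8 (reductive Ireland–Claisen ring contraction). The hydride may attack the lactone carbonyl, and the one-pot enolate trapping may fail. The fallback sets out from 20 and comes back at 24, separating reduction from rearrangement. Neutral copper hydride [(Ph3P)CuH]6 (PhH, rt) gives the isolated saturated lactone methyl (2E,6Z,10E)-11-[(2R,3R)-3-(methoxymethoxy)-5-methyl-6-oxooxan-2-yl]-3-methyl-7-[(trimethylsilyl)methyl]dodeca-2,6,10-trienoate F1 (both C-methyl epimers). The ketene silyl acetal is then made by deprotonation (LDA, Me3SiCl/Et3N, THF, −78 °C) and rearranged at 100 °C to 24.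

Step 12 (carboxyl-directed reduction). The intramolecular hydride delivery is unprecedented for a γ-keto acid, and an undirected reduction would probably come from the open β-face and give the wrong 2α-alcohol. The fallback sets out from 27 and comes back at 30, using inversion instead of facial control. Allyl bromide/K2CO3 (DMF) gives the allyl ester prop-2-en-1-yl (1R,4aR,5S,8aS)-5-[(3E)-5-methoxy-3-methyl-5-oxopent-3-en-1-yl]-1,4a-dimethyl-6-methylidene-3-oxodecahydronaphthalene-1-carboxylate F3. LiBH(s-Bu)3 (THF, −78 °C, cold quench) gives the 2α-alcohol prop-2-en-1-yl (1R,3R,4aR,5S,8aS)-3-hydroxy-5-[(3E)-5-methoxy-3-methyl-5-oxopent-3-en-1-yl]-1,4a-dimethyl-6-methylidenedecahydronaphthalene-1-carboxylate F4. Mitsunobu inversion (PPh3, DIAD, 4-nitrobenzoic acid) gives the 2β-ester prop-2-en-1-yl (1R,3S,4aR,5S,8aS)-5-[(3E)-5-methoxy-3-methyl-5-oxopent-3-en-1-yl]-1,4a-dimethyl-6-methylidene-3-[(4-nitrobenzoyl)oxy]decahydronaphthalene-1-carboxylate F5. Pd(PPh3)4/morpholine (allyl ester) followed by LiOH (benzoate and methyl ester) gives 30.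

**Further compounds**
F1 | step 8 | methyl (2E,6Z,10E)-11-[(2R,3R)-3-(methoxymethoxy)-5-methyl-6-oxooxan-2-yl]-3-methyl-7-[(trimethylsilyl)methyl]dodeca-2,6,10-trienoate (both C5 epimers of the oxane) | CC1C[C@@H](OCOC)[C@@H](/C(C)=C/CC/C(C[Si](C)(C)C)=C/CC/C(C)=C/C(=O)OC)OC1=O
F2 | step 11 | (1R,2S)-2-[(7E)-4-bromo-9-methoxy-7-methyl-3-methylidene-9-oxonon-7-en-1-yl]-1,3-dimethyl-5-oxocyclohex-3-ene-1-carboxylic acid (both bromide epimers) | COC(=O)/C=C(C)/CCC(Br)C(=C)CC[C@H]1C(C)=CC(=O)C[C@@]1(C)C(=O)O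
F3 | step 12 | prop-2-en-1-yl (1R,4aR,5S,8aS)-5-[(3E)-5-methoxy-3-methyl-5-oxopent-3-en-1-yl]-1,4a-dimethyl-6-methylidene-3-oxodecahydronaphthalene-1-carboxylate | C=C1CC[C@H]2[C@](C)(CC(=O)C[C@@]2(C)C(=O)OCC=C)[C@H]1CC/C(C)=C/C(=O)OC
F4 | step 12 | prop-2-en-1-yl (1R,3R,4aR,5S,8aS)-3-hydroxy-5-[(3E)-5-methoxy-3-methyl-5-oxopent-3-en-1-yl]-1,4a-dimethyl-6-methylidenedecahydronaphthalene-1-carboxylate | C=C1CC[C@H]2[C@](C)(C[C@@H](O)C[C@@]2(C)C(=O)OCC=C)[C@H]1CC/C(C)=C/C(=O)OC
F5 | step 12 | prop-2-en-1-yl (1R,3S,4aR,5S,8aS)-5-[(3E)-5-methoxy-3-methyl-5-oxopent-3-en-1-yl]-1,4a-dimethyl-6-methylidene-3-[(4-nitrobenzoyl)oxy]decahydronaphthalene-1-carboxylate | C=C1CC[C@H]2[C@](C)(C[C@H](OC(=O)c3ccc(cc3)[N+](=O)[O-])C[C@@]2(C)C(=O)OCC=C)[C@H]1CC/C(C)=C/C(=O)OC
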